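The route rests on the bond between C6 of the chromanone's benzene ring and the benzylic carbon of the octanoic acid chain. It is formed by an NHC-catalysed redox annulation of oct-2-ynal with the enol-like C5–OH/C6–H edge of an open-chain, prenylated tigloylphloroglucinol in which C6 is the only free ring carbon: one operation makes the aryl–C bond, sets the (R) centre, reaches the acid oxidation level and ties O5 and the carboxyl carbon into a six-membered lactone. This temporary dihydrocoumarin ring leaves only the hydroxyl beside the prenyl group free, so a later quinidine-catalysed oxa-Michael closure gives the cis-(2S,3R)-chromanone with a single regiochemistry; opening the lactone ends the synthesis.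

Key step: step 5

Remark on the chemistry: the 2,3-dimethyl pair of the target is cis, the kinetically formed and base-labile arrangement, so the chromanone is closed late and all earlier steps avoid base. The sense of induction of the triazolium salt (step 5) and of quinidine (step 6) is assigned by analogy; the mirror-image or pseudo-enantiomeric catalyst is available in both cases.

Step 1
Reactants: 1 phloroglucinol; 2 tigloyl chloride
Product: 3 (E)-2-methyl-1-(2,4,6-trihydroxyphenyl)but-2-en-1-one
Conditions: AlCl3 (4 equiv), PhNO2/CH2Cl2, 0 °C to rt; ice/1 M HCl work-up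
Reagents that add atoms: none
Why: Friedel–Crafts acylation of the threefold-symmetric, threefold-activated arene can give only one C-acyl regioisomer, the aluminium chelate of the product resists a second acylation, and without base or heat the ortho-hydroxy tigloyl ketone is expected to stay open (no stereocentre is formed).

Step 2
Reactants: 3 (E)-2-methyl-1-(2,4,6-trihydroxyphenyl)but-2-en-1-one; 4 methanol
Product: 5 (E)-1-(2,6-dihydroxy-4-methoxyphenyl)-2-methylbut-2-en-1-one
Conditions: PPh3, DIAD, THF, 0 °C (one equivalent of 4)
Reagents that add atoms: none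
Why: Mitsunobu etherification alkylates the most acidic phenol, here the para hydroxyl that is not held in the hydrogen bond to the ketone, and its neutral medium avoids the phenoxide-driven oxa-Michael closure that carbonate bases would start.

Step 3
Reactants: 5 (E)-1-(2,6-dihydroxy-4-methoxyphenyl)-2-methylbut-2-en-1-one; 6 prenol
Product: 7 (E)-1-[2-hydroxy-4-methoxy-6-(3-methylbut-2-en-1-yloxy)phenyl]-2-methylbut-2-en-1-one
Conditions: PPh3, DIAD, THF, 0 °C to rt
Reagents that add atoms: none
Why: A second Mitsunobu etherification, a reaction known for chelated 5-hydroxy-4-oxo phenols, alkylates one of the two equivalent ortho hydroxyls, and the remaining hydroxyl, then locked in the hydrogen bond to the carbonyl, should stay untouched.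

Step 4
Reactants: 7 (E)-1-[2-hydroxy-4-methoxy-6-(3-methylbut-2-en-1-yloxy)phenyl]-2-methylbut-2-en-1-one
Product: 10 (E)-1-[2,6-dihydroxy-4-methoxy-3-(3-methylbut-2-en-1-yl)phenyl]-2-methylbut-2-en-1-one, via ortho-dienone 8 (not isolated), via para-dienone 9 (not isolated)
Conditions: Eu(fod)3 (10 mol%), CHCl3, 60 °C, sealed tube
Reagents that add atoms: none
Why: In this lanthanide-promoted tandem aromatic Claisen–Cope rearrangement the first [3,3] shift places a 1,1-dimethylallyl group on the ortho carbon (8), the europium-bound dienone should undergo the second [3,3] shift to the para carbon (9) faster than it enolises, and tautomerisation gives the normal prenyl group on the carbon between OH and OMe.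

Step 5
Reactants: 10 (E)-1-[2,6-dihydroxy-4-methoxy-3-(3-methylbut-2-en-1-yl)phenyl]-2-methylbut-2-en-1-one; 11 oct-2-ynal
Product: 12 (4R)-7-hydroxy-5-methoxy-6-(3-methylbut-2-en-1-yl)-8-[(E)-2-methylbut-2-enoyl]-4-pentyl-3,4-dihydro-2H-chromen-2-one
Conditions: aminoindanol-derived N-mesityl triazolium chloride (10 mol%, single antipode), toluene, 40 °C, no added base
Reagents that add atoms: none
Why: The carbene adds to the ynal and an internal redox (hydroxy-enamine, allenol, proton shift) gives the (E)-oct-2-enoyl azolium; the acidic 6-OH of 10 adds to its carbonyl and the hemiketal passes aryl C5 to the β-carbon by a [3,3] shift (equivalently, C5 adds in a conjugate sense), after which acyl transfer to O6 releases the catalyst. The closest known reaction type is the NHC-catalysed redox annulation of ynals with kojic acids, naphthols and other acidic stable enols, which gives dihydropyranones and dihydrocoumarins without added base. The lactone ring closes by 6-exo-trig acyl substitution at the acyl azolium, so the overall process is a formal [3+3] annulation across the C5–C6(OH) edge of 10 (C6–C5(OH) of the future chromanone). The new benzylic centre is under catalyst control: the aminoindanol backbone shields one face of the planar enoyl azolium, and the antipode expected to give 4R is used. Site selectivity is fixed by the substrate, since C5 is the only unsubstituted ring carbon and O6 the only oxygen next to it, while acylation of the other hydroxyl is reversible under carbene catalysis. The chemoselectivity the step needs, no closure of the free hydroxyl onto the tigloyl enone, is secured by the base-free medium in which chloride is the only base.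

Step 6
Reactants: 12 (4R)-7-hydroxy-5-methoxy-6-(3-methylbut-2-en-1-yl)-8-[(E)-2-methylbut-2-enoyl]-4-pentyl-3,4-dihydro-2H-chromen-2-one
Product: 13 (4R,8S,9R)-5-methoxy-8,9-dimethyl-6-(3-methylbut-2-en-1-yl)-4-pentyl-3,4,8,9-tetrahydro-2H,10H-pyrano[2,3-f]chromene-2,10-dione
Conditions: quinidine (20 mol%), PhCl, rt
Reagents that add atoms: none
Why: In this cinchona-alkaloid-catalysed asymmetric intramolecular oxa-Michael addition (6-endo-trig), a reaction known for 7-hydroxy-8-tigloylcoumarins, the quinuclidine nitrogen activates the only free phenol and the catalyst hydroxyl binds the ketone, so that face-selective C–O bond formation sets C8 (S) and kinetic protonation of the enol sets C9 (R), the cis pair; quinine would give the mirror-image pair at these two centres.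

Step 7
Reactants: 13 (4R,8S,9R)-5-methoxy-8,9-dimethyl-6-(3-methylbut-2-en-1-yl)-4-pentyl-3,4,8,9-tetrahydro-2H,10H-pyrano[2,3-f]chromene-2,10-dione
Product: 14 (3R)-3-[(2S,3R)-5-hydroxy-7-methoxy-2,3-dimethyl-8-(3-methylbut-2-en-1-yl)-4-oxo-3,4-dihydro-2H-chromen-6-yl]octanoic acid
Conditions: LiOH (2.2 equiv), THF/H2O 3:1, 0 °C, short reaction time; then cold 1 M HCl to pH 3
Reagents that add atoms: lithium hydroxide, [Li+].[OH-]
Why: Saponification of the phenyl-ester-type lactone should be much faster than enolisation of the chromanone at 0 °C, the liberated phenoxide conjugated with the ketone lowers the acidity of the C3 hydrogen further, and the hydrogen-bonded 5-hydroxyl should not relactonise on cold acidification, so all three stereocentres are expected to be retained.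

Compound list
1 | phloroglucinol (benzene-1,3,5-triol) | Oc1cc(O)cc(O)c1 | starting material
2 | tigloyl chloride, (E)-2-methylbut-2-enoyl chloride | C/C=C(\C)C(=O)Cl | starting material
3 | (E)-2-methyl-1-(2,4,6-trihydroxyphenyl)but-2-en-1-one | C/C=C(\C)C(=O)c1c(O)cc(O)cc1O | intermediate
4 | methanol | CO | starting material
5 | (E)-1-(2,6-dihydroxy-4-methoxyphenyl)-2-methylbut-2-en-1-one | C/C=C(\C)C(=O)c1c(O)cc(OC)cc1O | intermediate
6 | prenol, 3-methylbut-2-en-1-ol | CC(C)=CCO | starting material
7 | (E)-1-[2-hydroxy-4-methoxy-6-(3-methylbut-2-en-1-yloxy)phenyl]-2-methylbut-2-en-1-one | C/C=C(\C)C(=O)c1c(O)cc(OC)cc1OCC=C(C)C | intermediate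
8 | ortho-dienone, 3-hydroxy-5-methoxy-6-(2-methylbut-3-en-2-yl)-2-[(E)-2-methylbut-2-enoyl]cyclohexa-2,4-dien-1-one | C/C=C(\C)C(=O)C1=C(O)C=C(OC)C(C(C)(C)C=C)C1=O | intermediate (not isolated)
9 | para-dienone, 3-hydroxy-5-methoxy-4-(3-methylbut-2-en-1-yl)-2-[(E)-2-methylbut-2-enoyl]cyclohexa-2,5-dien-1-one | C/C=C(\C)C(=O)C1=C(O)C(CC=C(C)C)C(OC)=CC1=O | intermediate (not isolated)
10 | (E)-1-[2,6-dihydroxy-4-methoxy-3-(3-methylbut-2-en-1-yl)phenyl]-2-methylbut-2-en-1-one | C/C=C(\C)C(=O)c1c(O)cc(OC)c(CC=C(C)C)c1O | intermediate
11 | oct-2-ynal | CCCCCC#CC=O | starting material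
12 | (4R)-7-hydroxy-5-methoxy-6-(3-methylbut-2-en-1-yl)-8-[(E)-2-methylbut-2-enoyl]-4-pentyl-3,4-dihydro-2H-chromen-2-one | CCCCC[C@@H]1CC(=O)Oc2c1c(OC)c(CC=C(C)C)c(O)c2C(=O)/C(C)=C/C | intermediate
13 | (4R,8S,9R)-5-methoxy-8,9-dimethyl-6-(3-methylbut-2-en-1-yl)-4-pentyl-3,4,8,9-tetrahydro-2H,10H-pyrano[2,3-f]chromene-2,10-dione (cis-8,9-dimethyl) | CCCCC[C@@H]1CC(=O)Oc2c1c(OC)c(CC=C(C)C)c1O[C@@H](C)[C@@H](C)C(=O)c21 | intermediate
14 | (3R)-3-[(2S,3R)-5-hydroxy-7-methoxy-2,3-dimethyl-8-(3-methylbut-2-en-1-yl)-4-oxo-3,4-dihydro-2H-chromen-6-yl]octanoic acid | CCCCC[C@H](CC(=O)O)c1c(O)c2c(c(CC=C(C)C)c1OC)O[C@@H](C)[C@@H](C)C2=O | target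

Total step count: 7. Longest linear sequence: 7 steps (fully linear from phloroglucinol).

Steps most likely to fail

Step 5. The carbon–carbon bond formation at the hindered, carbonyl-conjugated phenol may be slow while the acyl azolium is drained by O-acylation. Facial control may be insufficient. Traces of base may also start ring closure of the tigloyl ketone. The fallback sets out from 10 and returns at 12, and makes the same bond through iminium activation instead of an acyl azolium. Compound 10 and (E)-oct-2-enal are combined with a diarylprolinol silyl ether (the enantiomer leading to 4R) and benzoic acid in toluene at 0 °C. Conjugate Friedel–Crafts addition of C5, followed by hemiacetal formation with the neighbouring hydroxyl, should give the lactol (E)-1-[(4R)-2,7-dihydroxy-5-methoxy-6-(3-methylbut-2-en-1-yl)-4-pentyl-3,4-dihydro-2H-chromen-8-yl]-2-methylbut-2-en-1-one F1. Silver carbonate on Celite (benzene, reflux) would then oxidise the lactol to lactone 12.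

Step 6. The cis relationship may erode through enolisation at C9, a drift toward the more stable trans arrangement, during the ring closure. The fallback sets out from 12 and returns at 13, and sets C9 in a separate kinetic protonation. The ring closure is run as in step 6 and the product, 13 together with its C9 epimer (4R,8S,9S)-5-methoxy-8,9-dimethyl-6-(3-methylbut-2-en-1-yl)-4-pentyl-3,4,8,9-tetrahydro-2H,10H-pyrano[2,3-f]chromene-2,10-dione F2, is not separated. TMSOTf and Et3N (CH2Cl2, −78 °C) should convert both into the one silyl enol ether (4R,8S)-5-methoxy-8,9-dimethyl-6-(3-methylbut-2-en-1-yl)-4-pentyl-10-(trimethylsilyloxy)-3,4-dihydro-2H,8H-pyrano[2,3-f]chromen-2-one F3. Protodesilylation with a Brønsted acid in wet THF at low temperature should deliver the proton to C9 anti to the pseudo-axial C8 methyl group and return cis-configured 13.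

Step 4. The first dienone may enolise before the Cope shift, which would leave a 1,1-dimethylallyl group on the ortho carbon, and the Lewis acid may induce cyclisation of the enone or of the prenyl group. The fallback sets out from 5 and returns at 10, replacing steps 3 and 4. Palladium-catalysed O-allylation of 5 with tert-butyl 2-methylbut-3-en-2-yl carbonate (Pd(PPh3)4, THF, 0 °C) should give the tertiary ether (E)-1-[2-hydroxy-4-methoxy-6-(2-methylbut-3-en-2-yloxy)phenyl]-2-methylbut-2-en-1-one F4. A single ortho-Claisen rearrangement of this ether (toluene, 110 °C) would place a normal prenyl group on the only free ortho carbon and give 10 directly.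

Further compounds
F1 | step 5 | (E)-1-[(4R)-2,7-dihydroxy-5-methoxy-6-(3-methylbut-2-en-1-yl)-4-pentyl-3,4-dihydro-2H-chromen-8-yl]-2-methylbut-2-en-1-one (lactol, mixture at C2) | CCCCC[C@@H]1CC(O)Oc2c1c(OC)c(CC=C(C)C)c(O)c2C(=O)/C(C)=C/C
F2 | step 6 | (4R,8S,9S)-5-methoxy-8,9-dimethyl-6-(3-methylbut-2-en-1-yl)-4-pentyl-3,4,8,9-tetrahydro-2H,10H-pyrano[2,3-f]chromene-2,10-dione (trans-8,9-dimethyl) | CCCCC[C@@H]1CC(=O)Oc2c1c(OC)c(CC=C(C)C)c1O[C@@H](C)[C@H](C)C(=O)c21
F3 | step 6 | (4R,8S)-5-methoxy-8,9-dimethyl-6-(3-methylbut-2-en-1-yl)-4-pentyl-10-(trimethylsilyloxy)-3,4-dihydro-2H,8H-pyrano[2,3-f]chromen-2-one | CCCCC[C@@H]1CC(=O)Oc2c1c(OC)c(CC=C(C)C)c1O[C@@H](C)C(C)=C(O[Si](C)(C)C)c21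
F4 | step 4 | (E)-1-[2-hydroxy-4-methoxy-6-(2-methylbut-3-en-2-yloxy)phenyl]-2-methylbut-2-en-1-one | C/C=C(\C)C(=O)c1c(O)cc(OC)cc1OC(C)(C)C=C
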